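**Plan**

- Retrosynthetic cuts: first the coumarate ester C–O bond and the acid-labile masks. Then, in the benzene ring, the two bonds aryl C1′–C(=O) and aryl C2′–O of the ortho-hydroxyaryl ketone: the acyl carbon on C1′ and the hydroxyl on the neighbouring C2′, with the acyl carbon one CH2 away from C2 of the oxepene, are the pair of adjacent groups an aryne takes up from a CH2–CO2H arm.
- Further cuts: the C5=C6 alkene of the 2,3,4,7-tetrahydrooxepine (metathesis), the sp2–sp3 bond between the C6 substituent and its chain, the O1–C7 ether bond, and the C2–CH2 bond of the arm (aldol).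
- Forward order: α-keto ester, then aldol (sets C2), O-alkylation at O1, B-alkyl coupling of the side chain, and ring-closing metathesis (the only ring that is built). The aromatic ring is then attached by aryne insertion, followed by dechlorination, desilylation, coumaroylation and acidolysis.
- Stereochemistry: the only stereocentre, quaternary C2 (R), comes from a copper bis(oxazoline)-catalysed Mukaiyama aldol and has no hydrogen to lose afterwards. The (E) side-chain alkene comes from a stabilised Wittig reagent, the (E) cinnamate from p-coumaric acid.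

Key step: step 15

Remark: the facial preference of the copper-catalysed aldol is taken to be that known for simple pyruvate esters, with the butenyl chain in the place of methyl. The absolute configuration of the aldol product should be confirmed by correlation, and the hydroxy acid stage offers a point for enantiomeric enrichment by crystallisation if needed.

**Aryne precursor**

Step 1
Reactants: 1 2-chlorobenzene-1,3-diol
Product: 2 2-chloro-3-(methoxymethoxy)phenol
Conditions: MOMCl (1.0 equiv), i-Pr2NEt, CH2Cl2, 0 °C → rt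
Reagents that add atoms: chloromethyl methyl ether, COCCl
Why: O-alkylation of one phenol of the symmetrical diol with the reactive α-chloro ether (statistical monoprotection) should give mainly the mono-ether, which is separable from recovered diol and bis-ether.

Step 2
Reactants: 2 2-chloro-3-(methoxymethoxy)phenol
Product: 3 2-chloro-3-(methoxymethoxy)phenyl N-isopropylcarbamate
Conditions: i-PrNCO, Et3N (cat.), CH2Cl2, rt
Reagents that add atoms: isopropyl isocyanate, CC(C)N=C=O
Why: Amine-catalysed addition of the phenol to the isocyanate (carbamoylation) installs a carbamate that is both the strongest ortho-directing group in the ring and easy to remove later.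

Step 3
Reactants: 3 2-chloro-3-(methoxymethoxy)phenyl N-isopropylcarbamate
Product: 7 2-chloro-3-(methoxymethoxy)-6-(trimethylsilyl)phenyl N-isopropylcarbamate, via N-silyl carbamate 4 (not isolated), via aryllithium 5 (not isolated), via N-silyl arylsilane 6 (not isolated)
Conditions: TBSOTf, TMEDA, Et2O, 0 °C → rt; n-BuLi, TMEDA, −78 °C; Me3SiCl, −78 °C → rt; aq. NaHSO4
Reagents that add atoms: chlorotrimethylsilane, C[Si](C)(C)Cl
Why: Directed ortho-metalation, in which the carbamate, N-silylated in situ so that it has no acidic hydrogen, guides n-BuLi to its only free ortho position C6 (the other is blocked by chlorine and the methoxymethoxy group is the weaker director), Me3SiCl traps the aryllithium and the N-silyl group falls off on work-up.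

Step 4
Reactants: 7 2-chloro-3-(methoxymethoxy)-6-(trimethylsilyl)phenyl N-isopropylcarbamate
Product: 9 2-chloro-3-(methoxymethoxy)-6-(trimethylsilyl)phenyl trifluoromethanesulfonate, via phenol 8 (not isolated)
Conditions: DBU, Et2NH, MeCN, 40 °C; then PhNTf2, rt
Reagents that add atoms: N-phenylbis(trifluoromethanesulfonimide), O=S(=O)(N(c1ccccc1)S(=O)(=O)C(F)(F)F)C(F)(F)F
Why: E1cB cleavage of the N–H carbamate by DBU releases the phenoxide and isopropyl isocyanate, which Et2NH traps as a urea, and the phenoxide is sulfonylated in the same flask to the ortho-silylaryl triflate.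

**Side-chain diene**

Step 5
Reactants: 10 prop-2-enal (acrolein) and 11 ethyl 2-(triphenyl-λ5-phosphanylidene)propanoate
Product: 12 ethyl (2E)-2-methylpenta-2,4-dienoate
Conditions: CH2Cl2, 0 °C → rt
Reagents that add atoms: none
Why: Wittig olefination with the stabilised α-methyl ylide is reversible at the oxaphosphetane stage and should therefore give the (E)-trisubstituted enoate.

Step 6
Reactants: 12 ethyl (2E)-2-methylpenta-2,4-dienoate
Product: 13 (2E)-2-methylpenta-2,4-dien-1-ol
Conditions: i-Bu2AlH (2.2 equiv), CH2Cl2, −78 °C; aq. potassium sodium tartrate (KNaC4H4O6)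
Reagents that add atoms: none
Why: Hydride reduction of the ester with two equivalents of i-Bu2AlH gives the allylic alcohol by 1,2-addition and leaves the diene and its geometry untouched.

Step 7
Reactants: 13 (2E)-2-methylpenta-2,4-dien-1-ol
Product: 14 tert-butyl{[(2E)-2-methylpenta-2,4-dien-1-yl]oxy}diphenylsilane
Conditions: TBDPSCl, imidazole, CH2Cl2, 0 °C → rt
Reagents that add atoms: tert-butyl(chloro)diphenylsilane, CC(C)(C)[Si](Cl)(c1ccccc1)c1ccccc1
Why: Imidazole-promoted silylation of the primary allylic alcohol gives a non-volatile silyl ether that should tolerate hydroboration, cross-coupling, metathesis and aqueous base.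

**Core and end game**

Step 8
Reactants: 15 S-tert-butyl ethanethioate
Product: 16 {[1-(tert-butylsulfanyl)ethenyl]oxy}trimethylsilane
Conditions: LiN(i-Pr)2, THF, −78 °C; Me3SiCl, −78 °C → rt
Reagents that add atoms: chlorotrimethylsilane, C[Si](C)(C)Cl
Why: Kinetic enolisation of the thioester and O-silylation of the lithium enolate (enol silane formation) give the silyl ketene thioacetal needed for the aldol.

Step 9
Reactants: 17 di-tert-butyl oxalate and 18 but-3-en-1-ylmagnesium bromide
Product: 19 tert-butyl 2-oxohex-5-enoate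
Conditions: 17 (1.5 equiv), THF, −78 °C; aq. NH4Cl at −78 °C
Reagents that add atoms: none
Why: Acylation of the Grignard reagent by the oxalate diester stops at the tetrahedral magnesium hemiketal at −78 °C, which collapses to the α-keto ester only on quenching, so a second addition is avoided.

Step 10
Reactants: 19 tert-butyl 2-oxohex-5-enoate and 16 {[1-(tert-butylsulfanyl)ethenyl]oxy}trimethylsilane
Product: 21 tert-butyl (2R)-2-[2-(tert-butylsulfanyl)-2-oxoethyl]-2-hydroxyhex-5-enoate, via silyl ether 20 (not isolated)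
Conditions: Cu(OTf)2 (10 mol %), (4R,4′R)-2,2′-(propane-2,2-diyl)bis(4-tert-butyl-4,5-dihydro-1,3-oxazole) (11 mol %), THF, −78 °C; then 1 M HCl, THF, rt
Reagents that add atoms: none
Why: Catalytic enantioselective Mukaiyama aldol addition, in which the α-keto ester chelates divalent copper through both carbonyl oxygens in a square-planar complex, the tert-butyl group of the (R,R) ligand covers the si face of the ketone and the silyl ketene thioacetal adds to the re face to set the (R) tertiary carbinol, the silyl ether being cleaved by the acid work-up.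

Step 11
Reactants: 21 tert-butyl (2R)-2-[2-(tert-butylsulfanyl)-2-oxoethyl]-2-hydroxyhex-5-enoate
Product: 22 (3R)-3-(tert-butoxycarbonyl)-3-hydroxyhept-6-enoic acid
Conditions: LiOH·H2O, THF/H2O (3:1), 0 °C; then aq. HCl to pH 3
Reagents that add atoms: lithium hydroxide, [Li+].[OH-]
Why: Saponification, in which hydroxide attacks the unhindered thioester carbonyl far faster than the tert-butyl ester on the quaternary carbon and, at 0 °C, faster than retro-aldol cleavage, so the stereocentre is kept.

Step 12
Reactants: 22 (3R)-3-(tert-butoxycarbonyl)-3-hydroxyhept-6-enoic acid and 23 2,3-dibromoprop-1-ene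
Product: 24 (3R)-3-[(2-bromoprop-2-en-1-yl)oxy]-3-(tert-butoxycarbonyl)hept-6-enoic acid
Conditions: NaH (2.3 equiv), THF/DMF (4:1), 0 °C; 23 (1.2 equiv), 0 °C → rt; aq. HCl to pH 3
Reagents that add atoms: none
Why: Williamson etherification of the dianion, in which the tertiary alkoxide is far more nucleophilic than the carboxylate towards the allylic bromide, while the carboxylate form of the arm closes the retro-aldol and E1cB pathways that an ester arm would open.

Step 13
Reactants: 24 (3R)-3-[(2-bromoprop-2-en-1-yl)oxy]-3-(tert-butoxycarbonyl)hept-6-enoic acid and 14 tert-butyl{[(2E)-2-methylpenta-2,4-dien-1-yl]oxy}diphenylsilane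
Product: 26 (3R)-3-(tert-butoxycarbonyl)-3-{[(5E)-7-{[tert-butyl(diphenyl)silyl]oxy}-6-methyl-2-methylidenehept-5-en-1-yl]oxy}hept-6-enoic acid, via alkylborane 25 (not isolated)
Conditions: 14 (1.6 equiv), 9-BBN-H (1.5 equiv), THF, 0 °C → rt; then 24, PdCl2(dppf) (5 mol %), AsPh3, Cs2CO3, DMF/H2O, rt; acidify to pH 4
Reagents that add atoms: none
Why: Anti-Markovnikov hydroboration of the terminal vinyl group of the diene (the trisubstituted alkene is too hindered for 9-BBN-H) followed by B-alkyl Suzuki–Miyaura coupling with the vinyl bromide forms the sp3–sp2 bond and the 1,1-disubstituted alkene for metathesis, with the acid carried as its cesium salt.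

Step 14
Reactants: 26 (3R)-3-(tert-butoxycarbonyl)-3-{[(5E)-7-{[tert-butyl(diphenyl)silyl]oxy}-6-methyl-2-methylidenehept-5-en-1-yl]oxy}hept-6-enoic acid
Product: 27 2-[(2R)-2-(tert-butoxycarbonyl)-6-[(3E)-5-{[tert-butyl(diphenyl)silyl]oxy}-4-methylpent-3-en-1-yl]-2,3,4,7-tetrahydrooxepin-2-yl]acetic acid
Conditions: second-generation Grubbs catalyst (H2IMes)(PCy3)Cl2Ru=CHPh (5 mol %), CH2Cl2 (5 mM), 40 °C
Reagents that add atoms: none
Why: Ring-closing metathesis between the monosubstituted and the 1,1-disubstituted alkene closes the seven-membered ether with loss of ethene, helped by the quaternary carbon in the tether, while the trisubstituted side-chain alkene is too hindered to compete.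

Step 15
Reactants: 27 2-[(2R)-2-(tert-butoxycarbonyl)-6-[(3E)-5-{[tert-butyl(diphenyl)silyl]oxy}-4-methylpent-3-en-1-yl]-2,3,4,7-tetrahydrooxepin-2-yl]acetic acid and 9 2-chloro-3-(methoxymethoxy)-6-(trimethylsilyl)phenyl trifluoromethanesulfonate
Product: 29 tert-butyl (2R)-6-[(3E)-5-{[tert-butyl(diphenyl)silyl]oxy}-4-methylpent-3-en-1-yl]-2-{2-[2-chloro-6-hydroxy-3-(methoxymethoxy)phenyl]-2-oxoethyl}-2,3,4,7-tetrahydrooxepine-2-carboxylate, via aryne 28 (not isolated)
Conditions: 9 (2 equiv), CsF (5 equiv), THF, 125 °C, sealed tube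
Reagents that add atoms: none
Why: Fluoride strips the Me3Si group of 9 and triflate leaves, so aryne 28 forms slowly in the presence of the cesium carboxylate of 27; the carboxylate oxygen adds to the aryne carbon remote from chlorine, the aryl anion that results next to chlorine attacks the carbonyl of the aryl ester just made, and the four-membered alkoxide opens to the ketone phenoxide. The closest known reaction type is the fluoride-induced insertion of arynes into the C–O bond of carboxylic acids to give ortho-hydroxyaryl ketones, an intermolecular relative of the anionic Fries shift. No ring is closed (the four-membered alkoxide, formally a 4-exo-trig addition, is transient) and no stereocentre is made; the quaternary C2 has no hydrogen, and the product rests as a phenoxide whose α-CH2 is too weakly acidic for retro-oxa-Michael opening of the ether ring. Regioselectivity on the unsymmetrical aryne is needed and is secured by the chlorine, whose inductive pull distorts the triple bond so that the distal carbon is the electrophilic one and the negative charge develops beside chlorine, which places the new oxygen para to the methoxymethoxy group and the acyl group between OH and Cl. Chemoselectivity between the two carboxyl groups is secured by the tert-butyl ester at C2, which cannot add to the aryne, and the high temperature in THF lets acyl transfer outrun protonation of the aryl anion.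

Step 16
Reactants: 29 tert-butyl (2R)-6-[(3E)-5-{[tert-butyl(diphenyl)silyl]oxy}-4-methylpent-3-en-1-yl]-2-{2-[2-chloro-6-hydroxy-3-(methoxymethoxy)phenyl]-2-oxoethyl}-2,3,4,7-tetrahydrooxepine-2-carboxylate
Product: 30 tert-butyl (2R)-6-[(3E)-5-{[tert-butyl(diphenyl)silyl]oxy}-4-methylpent-3-en-1-yl]-2-{2-[2-hydroxy-5-(methoxymethoxy)phenyl]-2-oxoethyl}-2,3,4,7-tetrahydrooxepine-2-carboxylate
Conditions: Pd(OAc)2 (5 mol %), XPhos (2-dicyclohexylphosphino-2′,4′,6′-triisopropylbiphenyl, 10 mol %), HCO2Na, DMF, 80 °C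
Reagents that add atoms: none
Why: Palladium-catalysed hydrodechlorination, in which zerovalent palladium inserts into the aryl C–Cl bond activated by the ortho ketone, formate delivers hydride with loss of CO2 and reductive elimination gives the arene, while alkyl and silyl allylic ethers and trisubstituted alkenes are not substrates for this catalyst.

Step 17
Reactants: 30 tert-butyl (2R)-6-[(3E)-5-{[tert-butyl(diphenyl)silyl]oxy}-4-methylpent-3-en-1-yl]-2-{2-[2-hydroxy-5-(methoxymethoxy)phenyl]-2-oxoethyl}-2,3,4,7-tetrahydrooxepine-2-carboxylate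
Product: 31 tert-butyl (2R)-6-[(3E)-5-hydroxy-4-methylpent-3-en-1-yl]-2-{2-[2-hydroxy-5-(methoxymethoxy)phenyl]-2-oxoethyl}-2,3,4,7-tetrahydrooxepine-2-carboxylate
Conditions: Bu4NF, AcOH (1:1), THF, 0 °C → rt
Reagents that add atoms: none
Why: Fluoride-mediated desilylation, buffered with acetic acid so that the medium is not basic enough to open the β-alkoxy ketone by retro-oxa-Michael reaction or to touch the tert-butyl ester.

Step 18
Reactants: 31 tert-butyl (2R)-6-[(3E)-5-hydroxy-4-methylpent-3-en-1-yl]-2-{2-[2-hydroxy-5-(methoxymethoxy)phenyl]-2-oxoethyl}-2,3,4,7-tetrahydrooxepine-2-carboxylate and 32 (2E)-3-(4-hydroxyphenyl)prop-2-enoic acid (p-coumaric acid)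
Product: 33 tert-butyl (2R)-2-{2-[2-hydroxy-5-(methoxymethoxy)phenyl]-2-oxoethyl}-6-[(3E)-5-{[(2E)-3-(4-hydroxyphenyl)prop-2-enoyl]oxy}-4-methylpent-3-en-1-yl]-2,3,4,7-tetrahydrooxepine-2-carboxylate
Conditions: PPh3, DIAD, THF, 0 °C → rt
Reagents that add atoms: none
Why: Mitsunobu esterification, in which the primary allylic alcohol is activated as its oxyphosphonium ion and displaced in an SN2 step by the carboxylate of 32, the only group acidic enough to be deprotonated by the betaine, so the phenols of both partners stay free and the alkene stays in place.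

Step 19
Reactants: 33 tert-butyl (2R)-2-{2-[2-hydroxy-5-(methoxymethoxy)phenyl]-2-oxoethyl}-6-[(3E)-5-{[(2E)-3-(4-hydroxyphenyl)prop-2-enoyl]oxy}-4-methylpent-3-en-1-yl]-2,3,4,7-tetrahydrooxepine-2-carboxylate
Product: 34 (2R)-2-[2-(2,5-dihydroxyphenyl)-2-oxoethyl]-6-[(3E)-5-{[(2E)-3-(4-hydroxyphenyl)prop-2-enoyl]oxy}-4-methylpent-3-en-1-yl]-2,3,4,7-tetrahydrooxepine-2-carboxylic acid (CNP0602535.1)
Conditions: CF3CO2H/CH2Cl2 (1:4), H2O (5 equiv), 0 °C → rt, argon
Reagents that add atoms: none
Why: Acidolysis, in which trifluoroacetic acid cleaves the tert-butyl ester by loss of the tert-butyl cation as 2-methylpropene and hydrolyses the aryl methoxymethyl acetal, while the coumarate ester, the ring ether and the hydrogen-free stereocentre should be inert at this temperature.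

**Compound list**

1 | 2-chlorobenzene-1,3-diol | Oc1cccc(O)c1Cl | starting material
2 | 2-chloro-3-(methoxymethoxy)phenol | COCOc1cccc(O)c1Cl | intermediate
3 | 2-chloro-3-(methoxymethoxy)phenyl N-isopropylcarbamate | COCOc1cccc(OC(=O)NC(C)C)c1Cl | intermediate
4 | 2-chloro-3-(methoxymethoxy)phenyl N-[tert-butyl(dimethyl)silyl]-N-isopropylcarbamate | COCOc1cccc(OC(=O)N(C(C)C)[Si](C)(C)C(C)(C)C)c1Cl | intermediate
5 | [2-({[tert-butyl(dimethyl)silyl](isopropyl)carbamoyl}oxy)-3-chloro-4-(methoxymethoxy)phenyl]lithium | COCOc1ccc([Li])c(OC(=O)N(C(C)C)[Si](C)(C)C(C)(C)C)c1Cl | intermediate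
6 | 2-chloro-3-(methoxymethoxy)-6-(trimethylsilyl)phenyl N-[tert-butyl(dimethyl)silyl]-N-isopropylcarbamate | COCOc1ccc([Si](C)(C)C)c(OC(=O)N(C(C)C)[Si](C)(C)C(C)(C)C)c1Cl | intermediate
7 | 2-chloro-3-(methoxymethoxy)-6-(trimethylsilyl)phenyl N-isopropylcarbamate | COCOc1ccc([Si](C)(C)C)c(OC(=O)NC(C)C)c1Cl | intermediate
8 | 2-chloro-3-(methoxymethoxy)-6-(trimethylsilyl)phenol | COCOc1ccc([Si](C)(C)C)c(O)c1Cl | intermediate
9 | 2-chloro-3-(methoxymethoxy)-6-(trimethylsilyl)phenyl trifluoromethanesulfonate | COCOc1ccc([Si](C)(C)C)c(OS(=O)(=O)C(F)(F)F)c1Cl | intermediate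
10 | prop-2-enal (acrolein) | C=CC=O | starting material
11 | ethyl 2-(triphenyl-λ5-phosphanylidene)propanoate | CCOC(=O)C(C)=P(c1ccccc1)(c1ccccc1)c1ccccc1 | starting material
12 | ethyl (2E)-2-methylpenta-2,4-dienoate | C=C/C=C(\C)C(=O)OCC | intermediate
13 | (2E)-2-methylpenta-2,4-dien-1-ol | C=C/C=C(\C)CO | intermediate
14 | tert-butyl{[(2E)-2-methylpenta-2,4-dien-1-yl]oxy}diphenylsilane | C=C/C=C(\C)CO[Si](c1ccccc1)(c1ccccc1)C(C)(C)C | intermediate
15 | S-tert-butyl ethanethioate | CC(=O)SC(C)(C)C | starting material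
16 | {[1-(tert-butylsulfanyl)ethenyl]oxy}trimethylsilane | C=C(O[Si](C)(C)C)SC(C)(C)C | intermediate
17 | di-tert-butyl oxalate | CC(C)(C)OC(=O)C(=O)OC(C)(C)C | starting material
18 | but-3-en-1-ylmagnesium bromide | C=CCC[Mg]Br | starting material
19 | tert-butyl 2-oxohex-5-enoate | C=CCCC(=O)C(=O)OC(C)(C)C | intermediate
20 | tert-butyl (2R)-2-[2-(tert-butylsulfanyl)-2-oxoethyl]-2-[(trimethylsilyl)oxy]hex-5-enoate | C=CCC[C@@](CC(=O)SC(C)(C)C)(C(=O)OC(C)(C)C)O[Si](C)(C)C | intermediate
21 | tert-butyl (2R)-2-[2-(tert-butylsulfanyl)-2-oxoethyl]-2-hydroxyhex-5-enoate | C=CCC[C@@](CC(=O)SC(C)(C)C)(C(=O)OC(C)(C)C)O | intermediate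
22 | (3R)-3-(tert-butoxycarbonyl)-3-hydroxyhept-6-enoic acid | C=CCC[C@@](CC(=O)O)(C(=O)OC(C)(C)C)O | intermediate
23 | 2,3-dibromoprop-1-ene | C=C(Br)CBr | starting material
24 | (3R)-3-[(2-bromoprop-2-en-1-yl)oxy]-3-(tert-butoxycarbonyl)hept-6-enoic acid | C=CCC[C@@](CC(=O)O)(C(=O)OC(C)(C)C)OCC(Br)=C | intermediate
25 | 9-[(3E)-5-{[tert-butyl(diphenyl)silyl]oxy}-4-methylpent-3-en-1-yl]-9-borabicyclo[3.3.1]nonane | C/C(=C\CCB1C2CCCC1CCC2)CO[Si](c1ccccc1)(c1ccccc1)C(C)(C)C | intermediate
26 | (3R)-3-(tert-butoxycarbonyl)-3-{[(5E)-7-{[tert-butyl(diphenyl)silyl]oxy}-6-methyl-2-methylidenehept-5-en-1-yl]oxy}hept-6-enoic acid | C=CCC[C@@](CC(=O)O)(C(=O)OC(C)(C)C)OCC(=C)CC/C=C(\C)CO[Si](c1ccccc1)(c1ccccc1)C(C)(C)C | intermediate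
27 | 2-[(2R)-2-(tert-butoxycarbonyl)-6-[(3E)-5-{[tert-butyl(diphenyl)silyl]oxy}-4-methylpent-3-en-1-yl]-2,3,4,7-tetrahydrooxepin-2-yl]acetic acid | C/C(=C\CCC1=CCC[C@@](CC(=O)O)(C(=O)OC(C)(C)C)OC1)CO[Si](c1ccccc1)(c1ccccc1)C(C)(C)C | intermediate
28 | 3-chloro-4-(methoxymethoxy)benzyne | COCOC1=C(Cl)C#CC=C1 | intermediate
29 | tert-butyl (2R)-6-[(3E)-5-{[tert-butyl(diphenyl)silyl]oxy}-4-methylpent-3-en-1-yl]-2-{2-[2-chloro-6-hydroxy-3-(methoxymethoxy)phenyl]-2-oxoethyl}-2,3,4,7-tetrahydrooxepine-2-carboxylate | C/C(=C\CCC1=CCC[C@@](CC(=O)c2c(Cl)c(OCOC)ccc2O)(C(=O)OC(C)(C)C)OC1)CO[Si](c1ccccc1)(c1ccccc1)C(C)(C)C | intermediate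
30 | tert-butyl (2R)-6-[(3E)-5-{[tert-butyl(diphenyl)silyl]oxy}-4-methylpent-3-en-1-yl]-2-{2-[2-hydroxy-5-(methoxymethoxy)phenyl]-2-oxoethyl}-2,3,4,7-tetrahydrooxepine-2-carboxylate | C/C(=C\CCC1=CCC[C@@](CC(=O)c2cc(OCOC)ccc2O)(C(=O)OC(C)(C)C)OC1)CO[Si](c1ccccc1)(c1ccccc1)C(C)(C)C | intermediate
31 | tert-butyl (2R)-6-[(3E)-5-hydroxy-4-methylpent-3-en-1-yl]-2-{2-[2-hydroxy-5-(methoxymethoxy)phenyl]-2-oxoethyl}-2,3,4,7-tetrahydrooxepine-2-carboxylate | C/C(=C\CCC1=CCC[C@@](CC(=O)c2cc(OCOC)ccc2O)(C(=O)OC(C)(C)C)OC1)CO | intermediate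
32 | (2E)-3-(4-hydroxyphenyl)prop-2-enoic acid | O=C(O)/C=C/c1ccc(O)cc1 | starting material
33 | tert-butyl (2R)-2-{2-[2-hydroxy-5-(methoxymethoxy)phenyl]-2-oxoethyl}-6-[(3E)-5-{[(2E)-3-(4-hydroxyphenyl)prop-2-enoyl]oxy}-4-methylpent-3-en-1-yl]-2,3,4,7-tetrahydrooxepine-2-carboxylate | C/C(=C\CCC1=CCC[C@@](CC(=O)c2cc(OCOC)ccc2O)(C(=O)OC(C)(C)C)OC1)COC(=O)/C=C/c1ccc(O)cc1 | intermediate
34 | (2R)-2-[2-(2,5-dihydroxyphenyl)-2-oxoethyl]-6-[(3E)-5-{[(2E)-3-(4-hydroxyphenyl)prop-2-enoyl]oxy}-4-methylpent-3-en-1-yl]-2,3,4,7-tetrahydrooxepine-2-carboxylic acid | C/C(=C\CCC1=CCC[C@@](CC(=O)c2cc(O)ccc2O)(C(=O)O)OC1)COC(=O)/C=C/c1ccc(O)cc1 | target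

**Step count and risks**

Total step count: 19.
Longest linear sequence: 11 steps (steps 9 to 19, from di-tert-butyl oxalate 17; step 8 feeds into step 10, steps 5 to 7 into step 13, steps 1 to 4 into step 15).

Steps most likely to fail:

Step 15. The aryl anion may be protonated before the acyl shift, which stops the sequence at the O-aryl ester. Fluoride at 125 °C may also strip the silyl ether, after which the freed alcohol would add to the aryne, and the carboxylate may add with incomplete regiocontrol. The fallback makes the same aryl–oxygen and aryl–carbon bonds without an aryne and without fluoride. Acid 27 is esterified (EDC, DMAP, CH2Cl2) with 2-bromo-4-(methoxymethoxy)phenol F1, which is made from commercial 4-(methoxymethoxy)phenol and N-bromosuccinimide, to give the aryl ester 2-bromo-4-(methoxymethoxy)phenyl 2-[(2R)-2-(tert-butoxycarbonyl)-6-[(3E)-5-{[tert-butyl(diphenyl)silyl]oxy}-4-methylpent-3-en-1-yl]-2,3,4,7-tetrahydrooxepin-2-yl]acetate F2. Bromine–lithium exchange with n-BuLi in THF at −100 °C then gives the ortho-lithiated aryl ester, which undergoes the anionic Fries 1,3 O→C acyl shift. Because this ring carries no chlorine, the product is ketone 30, and the route is rejoined at step 17.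

Step 12. Alkylation of the hindered tertiary alkoxide may be slow, so that O-alkylation of the carboxylate or base-induced loss of HBr from the electrophile takes over. The fallback moves the etherification to the thioester stage and to acid catalysis. Hydroxy thioester 21 is treated with 2-bromoprop-2-en-1-yl 2,2,2-trichloroethanimidate F3 (from 2-bromoprop-2-en-1-ol, Cl3CCN and catalytic DBU) and catalytic CF3SO3H in CH2Cl2/cyclohexane. This gives tert-butyl (2R)-2-[(2-bromoprop-2-en-1-yl)oxy]-2-[2-(tert-butylsulfanyl)-2-oxoethyl]hex-5-enoate F4, and saponification of its thioester with LiOH as in step 11 gives acid 24, where the route is rejoined at step 13.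

Step 18. The allylic oxyphosphonium ion may be attacked at the far alkene carbon, giving allylic transposition, or by a phenolic oxygen instead of the carboxylate. The fallback separates activation from substitution. Alcohol 31 is converted with CBr4 and PPh3 in CH2Cl2 at 0 °C into tert-butyl (2R)-6-[(3E)-5-bromo-4-methylpent-3-en-1-yl]-2-{2-[2-hydroxy-5-(methoxymethoxy)phenyl]-2-oxoethyl}-2,3,4,7-tetrahydrooxepine-2-carboxylate F5. This bromide is displaced by the potassium carboxylate of 32, formed with KHCO3 in DMF at rt; hydrogencarbonate deprotonates only the carboxylic acid. The product is ester 33, and the route continues with step 19.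

**Further compounds**

F1 | step 15 | 2-bromo-4-(methoxymethoxy)phenol | COCOc1ccc(O)c(Br)c1
F2 | step 15 | 2-bromo-4-(methoxymethoxy)phenyl 2-[(2R)-2-(tert-butoxycarbonyl)-6-[(3E)-5-{[tert-butyl(diphenyl)silyl]oxy}-4-methylpent-3-en-1-yl]-2,3,4,7-tetrahydrooxepin-2-yl]acetate | C/C(=C\CCC1=CCC[C@@](CC(=O)Oc2ccc(OCOC)cc2Br)(C(=O)OC(C)(C)C)OC1)CO[Si](c1ccccc1)(c1ccccc1)C(C)(C)C
F3 | step 12 | 2-bromoprop-2-en-1-yl 2,2,2-trichloroethanimidate | C=C(Br)COC(=N)C(Cl)(Cl)Cl
F4 | step 12 | tert-butyl (2R)-2-[(2-bromoprop-2-en-1-yl)oxy]-2-[2-(tert-butylsulfanyl)-2-oxoethyl]hex-5-enoate | C=CCC[C@@](CC(=O)SC(C)(C)C)(C(=O)OC(C)(C)C)OCC(Br)=C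
F5 | step 18 | tert-butyl (2R)-6-[(3E)-5-bromo-4-methylpent-3-en-1-yl]-2-{2-[2-hydroxy-5-(methoxymethoxy)phenyl]-2-oxoethyl}-2,3,4,7-tetrahydrooxepine-2-carboxylate | C/C(=C\CCC1=CCC[C@@](CC(=O)c2cc(OCOC)ccc2O)(C(=O)OC(C)(C)C)OC1)CBr
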